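The first reading of a run, at 4.00 h, already shows how fast left-handed substrate is being cleared, so the reckoning for the flask starts there.

common to all: left-handed substrate 0.024 M; right-handed substrate 0.024 M
- Tuesday's: solid reagent 0.072 M; free catalyst 0.060 mM; run made earlier
- Friday's: solid reagent 0.072 M; free catalyst 0.24 mM; run made earlier
- Monday's: solid reagent 0.036 M; free catalyst 0.12 mM; run made earlier
- flask: solid reagent 0.0720 M; free catalyst 0.12 mM; time 40 h

- Tuesday's (time / h: right-handed substrate / %, left-handed substrate / %, left-handed product / %): 4.00: 49.8, 22.6, 28.9; 6.00: 50.3, 11.4, 39.5; 8.00: 49.9, 4.9, 43.9; 15.0: 49.3, 0.9, 48.9; 20.0: 48.3, 0.9, 50.1; 30.0: 49.8, 0.1, 49.3; 50.0: 49.4, 0.8, 49.4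
- Friday's (time / h: right-handed substrate / %, left-handed substrate / %, left-handed product / %): 4.00: 49.8, 10.9, 39.8; 6.00: 49.0, 1.8, 48.5; 8.00: 48.7, 0.2, 50.3; 15.0: 46.5, 0.1, 49.7; 20.0: 46.0, 0, 50.2; 30.0: 45.5, 0.2, 50.1; 50.0: 45.3, 0, 49.4
- Monday's (time / h: right-handed substrate / %, left-handed substrate / %, left-handed product / %): 4.00: 51.2, 15.6, 34.6; 12.0: 49.2, 0.4, 50.2; 20.0: 47.9, 0.8, 49.9; 30.0: 48.4, 0, 50.1; 50.0: 46.9, 0, 49.0

(standard deviation of a reading: 0.5 percentage points)

1. whether the excess of right-handed substrate over left-handed substrate among what is left of the two reaches 80 % by 40 h (yes / no)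
2. the highest excess of right-handed substrate over left-handed substrate among what is left of the two up to 40 h

- free catalyst is single-handed; left-handed substrate and right-handed substrate are mirror images of each other, charged as a racemate, each of them at the stated concentration
- as a solid, counted per litre of solution: solid reagent
- what was read earlier has a scatter of 0.5 percentage points, one standard deviation
- at the start none of the solid reagent is in solution

The flask's free catalyst is the geometric mean of Tuesday's and Friday's, and the geometric mean of their left-handed substrate at that time is 15.7 %. Monday's run, at the flask's catalyst with half the solid reagent, reads 15.6 %. The two stand 0.100 percentage points apart, with a scatter of 0.5 points on a reading, so Monday's reading is taken as the flask's at that time.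

From there the fall is read as pseudo-first-order: 0.382 h⁻¹ on Tuesday and 0.900 h⁻¹ on Friday. Catalyst raised by a factor 4.00 thus buys, as read, a factor 2.36 in rate. The flask's value is taken as the geometric mean, 0.587 h⁻¹, its clearance constant, the fractional loss of left-handed substrate per hour.

The wanted excess means left-handed substrate at 0.111 of right-handed substrate, which is 5.69 % on Monday's reading, so the flask should cross at 5.72 h. In Friday's run the loss of right-handed substrate, read from 8.00 h to 15.0 h against 20.0 h to 50.0 h, slows by a factor 13.5, and that slowing is read later than the crossing reckoned for the flask. Clearance held until 12.0 h leaves 0.143 % of left-handed substrate, an excess of 99.4 % in this reckoning.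

The forecast gives yes and a top of 99.3 %, crossing near 7 to 8 h against the 5.72 h reckoned here, with this ground: “Right-handed substrate barely reacts while left-handed remains”.

The flask gives yes, with a top of >99.9 %.

    partner + free catalyst + left-handed substrate → free catalyst + left-handed product (k = 320 M⁻² s⁻¹)
    partner + free catalyst + right-handed substrate → free catalyst + right-handed product (k = 1.70 M⁻² s⁻¹)
    partner + free catalyst → spent catalyst A (k = 0.00260 M⁻¹ s⁻¹)
    solid reagent ⇌ partner, rate k4*(cs4 - [partner]) while solid is left; crystals form when [partner] > cs4 (solubility = 22.0 mM, k = 7.60 × 10⁻⁵ s⁻¹)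
    free catalyst → spent catalyst B (k = 1.50 × 10⁻⁵ s⁻¹)

The flask crosses the wanted excess at 5.87 h, with 49.4 % of right-handed substrate left. Left-handed substrate then stands at 5.48 %, down from 15.3 % at 4.00 h, and against the 0.587 h⁻¹ carried from the readings the flask's clearance constant over that stretch is 0.549 h⁻¹.

The runs come from a simulation on assumed constants; noise was put on by code.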